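The coupling of dissolved substrate with reagent is slow: by that step alone, at the charged amounts, dissolved substrate has a half-life of 5.3 h.

solid substrate 0.50 M; reagent 1.50 equiv; time 15 h

* the target and solid product and idle adduct together standing at 15 h, as a percentage of the solid substrate charged
* concentration of dissolved substrate in solution at 15 h, in percent of saturation

- a species is counted by the solid substrate in it: one side product counts as two
- amounts and yields of target count solid product and idle adduct too
- for a step with 2 of a species take k times the square, and two of it per event
- given per volume of solution although it is solid: solid substrate, solid product
- at the start none of the solid substrate is in solution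
- dissolved substrate means what is dissolved; the solid is not counted in it
- run time (flask): 15 h

    solid substrate ⇌ dissolved substrate, rate k1*(cs1 - [dissolved substrate]) while solid is left; crystals form when [dissolved substrate] > cs1 (cs1 = 0.28 M, k1 = 0.076 min⁻¹)
    dissolved substrate + reagent → target (k2 = 0.0029 L mol⁻¹ min⁻¹)
    dissolved substrate + target → side product (k3 = 0.0072 L mol⁻¹ min⁻¹)
    solid product ⇌ target, rate k4*(cs4 - [target]) while solid is left; crystals form when [target] > cs4 (cs4 = 0.23 M, k4 = 0.083 min⁻¹)
    target → over-reaction product (k5 = 9.6 × 10⁻⁷ min⁻¹)
    reagent + target ⇌ idle adduct, settled at all times (K6 = 1.1 L mol⁻¹)
    2 reagent → self-condensation product (k7 = 0.0054 L mol⁻¹ min⁻¹)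

Dissolving takes about 13.2 min, far less than that half-life. So [dissolved substrate] should stay near 0.28 M while solid substrate is left, and for that time we expect a reading just under saturation.

But reagent has a quicker way out. Two reagent condense with a first half-life of 2.06 h, shorter than the 14.2 h it has in the coupling at that [dissolved substrate]. So we let self-condensation set [reagent]: the charge divided by one plus the count of those half-lives. The run holds 7.28 of them.

The coupling runs on this shrinking [reagent]. Summed over the run, it makes 0.0752 M times the logarithm of one plus that count, which gives 31.8% of the solid substrate charged. We call this the target budget: the target made by the end, whatever became of it.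

Target does not keep. Near saturation its loss to side product is pseudo-first-order, with a lifetime of 8.27 h, shorter than the run. So the target standing at the end must lie well below the budget, and by hand we stop there. The budget, 0.159 M, lies below 0.23 M, so we expect no solid product.

The forecast gave 10% (8.8% to 11.5%) and 99.3% (93% to 99.8%), holding that reagent “is lost mainly by self-condensation”.

The flask gives 9.73% and 99.3%.

In this flask, target made, counting what went into side product, reads 25.8%, which is 0.810 of the budget. In the flask with 1.2 M of solid substrate, the budget is 18.3% and the reading 14.8%, a ratio of 0.812. This flask is not at rest at 15 h: 2.58% of solid substrate and 8.3% of reagent still stand. By 150 h, side product reaches 69.2%, dissolved substrate falls to 30.7%, and the target, its other forms counted, falls to 0.0726%.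

Its constants are made up.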